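Slowness was my first question: which part of these flasks would still be creeping at the time asked?

in all of them: X 1.3 M
- spring: E 1 M; run made earlier
- summer: E 1.7 M; run made earlier
- dawn: E 2.2 M; run made earlier
- east: E 1.20 M; time 4.0 h
- north: E 1.80 M; time 4.0 h
- south-east: E 2.80 M; time 4.0 h

| run | time / min | X / % | J / % |
|---|---|---|---|
| spring | 25.0 | 62.3 | 2.3 |
| spring | 50.0 | 55.6 | 3.4 |
| spring | 80.0 | 52.9 | 4.0 |
| spring | 90.0 | 53.0 | 4.0 |
| spring | 120 | 51.9 | 4.2 |
| summer | 25.0 | 47.6 | 5.4 |
| summer | 50.0 | 39.7 | 8.0 |
| summer | 80.0 | 36.9 | 8.9 |
| summer | 90.0 | 36.9 | 8.5 |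
| summer | 120 | 35.2 | 8.8 |
| dawn | 10.0 | 54.0 | 3.2 |
| dawn | 30.0 | 37.3 | 7.3 |
| dawn | 60.0 | 30.0 | 10.5 |
| dawn | 80.0 | 28.3 | 11.5 |
| dawn | 120 | 26.8 | 11.4 |

(standard deviation of a reading: 0.3 percentage points)

- part of the X that has reacted at the end, east
- part of the X that has reacted at the end, north
- part of the X that has reacted at the end, south-east
- what raising the concentration of E from its lowest to its highest value here does to the part of the X that has reacted (changes below 5 percentage points count as none) (no change / it rises / it falls)

- what is said of Z includes G
- candidate steps: X + E -> L + Z; E + L -> Q + Z; E + Q -> J + Z; E + J -> D + Z; E + Z <-> G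

The readings gave me a ladder of times. On the lowest rung, in the dawn run, X had already fallen to 54.0% by 10.0 min. On the next rung, J slowed along with X: in the spring run it read 4.0% at 80.0 min and 4.2% at 120 min. Higher up, dawn's X still lost 1.5 percentage points between 80.0 min and 120 min, more than the scatter of 0.3 points. The time asked, 4.0 h, is twice that last reading, so I expected each new flask to have stopped by then, with its X a little lower than a line through the last readings gives.

With the same charge of X, the last X reading was 51.9% in spring and 26.8% in dawn, so I took E as the limiting reagent and reckoned in equivalents of E per X. X reacts in one step with E, so its logarithm is a clock. I called the exposure the natural logarithm of one over the fraction of X left: 0.656 in spring at 0.769 equivalents, 1.32 in dawn at 1.69. The gain in exposure per equivalent of E was 0.716. That line gave me 53.5% reacted in east, 66.6% in north, and, from an exposure of 1.65, 80.7% in south-east.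

The forecast printed 54%, 67% and 81.5%, each a little more than mine, and for the trend, it rises. It warned: “The south-east value is the least certain, as it lies beyond the data.”

The flasks gave 53.9%, 67.2% and 81.8%; from lowest to highest E, it rises, by 28 points.

    X + E → L + Z (k = 0.0440 /M/min)
    E + L → Q + Z (k = 0.0700 /M/min)
    E + Q → J + Z (k = 0.0760 /M/min)
    E + J → D + Z (k = 0.110 /M/min)
    E + Z ⇌ G, settled at all times (K = 1.30 /M)

South-east's exposure came to 1.70 against my 1.65. For the neighbour of north with 0.52 M of X, 3.46 equivalents, the line gave 92.4%, and that flask gave 93.9%. In east, G held 0.0238% of the E charge at 4.00 h, and with no binding the answer stood at 53.9%. South-east kept 0.18% of its E free at 4.00 h; by 40.0 h its X had gone from 18.2% to 18.0%, while L went from 19.6% to 19.4% and D from 28.1% to 28.6%.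

All runs were generated by integration for an exercise.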